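**Retrosynthetic overview**

1. Sequoiaflavone ⇐ hydrogenolysis of a penta-O-benzyl biflavone; ring C of unit 1 ⇐ I2/DMSO cyclisation of a 2'-hydroxychalcone built from a unit 2 flavone aldehyde and 2-benzyloxy-6-hydroxy-4-methoxyacetophenone.
2. Aldehyde ⇐ Pd-catalysed formylation of the ring B bromide; ring C of unit 2 ⇐ chalcone from a 3-aryl-2-hydroxy-4,6-bis(benzyloxy)acetophenone and 4-(benzyloxy)benzaldehyde.
3. Acetophenone ⇐ Hoesch acetylation and regioselective dibenzylation of a 2-arylphloroglucinol; the hydroxyl left free is the one beside the biaryl bond, which fixes the 8-aryl flavone.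
4. Feature: ring A of unit 2 is a phloroglucinol (oxygens on C5, C7, C8a) whose C8 carries C3' of ring B of unit 1. It maps onto a 3,5-dioxohexanoate in which C6 is the benzylic carbon of an arylacetic acid and bonds to the ester carbon C1, so the C8–C3' biaryl bond comes from (2-hydroxyphenyl)acetic acid without cross-coupling.
5. Ring order: ring A of unit 2 (step 5), ring C of unit 2 (step 9), ring C of unit 1 (step 13); ring B of both units and ring A of unit 1 come from starting materials.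

Key step: step 5

Assumption: the C8–C3' axis bears three small ortho substituents and is treated as freely rotating, in line with the target SMILES, which gives no axial configuration.
Assumption: 1-(2,6-dihydroxy-4-methoxyphenyl)ethanone is bought as such, which avoids a selective methylation of 2',4',6'-trihydroxyacetophenone.

**Route**

Step 1
Reactants: 1 (2-hydroxyphenyl)acetic acid
Product: 2 (5-bromo-2-hydroxyphenyl)acetic acid
Conditions: NBS (1.0 equiv), MeCN, 0 °C → rt
Reagents that add atoms: N-bromosuccinimide, O=C1CCC(=O)N1Br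
Why: Electrophilic aromatic bromination of a phenol, directed para to the hydroxyl (C5) because the other activated position is ortho and more hindered.

Step 2
Reactants: 2 (5-bromo-2-hydroxyphenyl)acetic acid
Product: 4 [2-(benzyloxy)-5-bromophenyl]acetic acid, via benzyl [2-(benzyloxy)-5-bromophenyl]acetate 3 (not isolated)
Conditions: BnBr (2.2 equiv), K2CO3, DMF, 60 °C; then NaOH (aq), MeOH, 60 °C; HCl
Reagents that add atoms: benzyl bromide, BrCc1ccccc1; sodium hydroxide, [Na+].[OH-]
Why: Williamson O-alkylation of phenoxide and carboxylate followed by saponification of the benzyl ester in the same flask should leave only the base-stable aryl benzyl ether.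

Step 3
Reactants: 4 [2-(benzyloxy)-5-bromophenyl]acetic acid
Product: 6 2-[2-(benzyloxy)-5-bromophenyl]-N-methoxy-N-methylacetamide, via 1-{[2-(benzyloxy)-5-bromophenyl]acetyl}-1H-imidazole 5 (not isolated)
Conditions: CDI, CH2Cl2, rt; then MeNH(OMe)·HCl, rt
Reagents that add atoms: N,O-dimethylhydroxylamine hydrochloride, CNOC.Cl; 1,1'-carbonyldiimidazole, O=C(n1ccnc1)n1ccnc1 (its imidazole ring is carried only by 5)
Why: Amide formation through the acyl imidazole gives the Weinreb amide, an acyl donor that stops cleanly at the ketone stage in the next step.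

Step 4
Reactants: 6 2-[2-(benzyloxy)-5-bromophenyl]-N-methoxy-N-methylacetamide; 7 methyl acetoacetate
Product: 9 methyl 6-[2-(benzyloxy)-5-bromophenyl]-3,5-dioxohexanoate, via methyl acetoacetate dianion 8 (not isolated)
Conditions: 7 (2.5 equiv), NaH, THF, 0 °C; n-BuLi, 0 °C; then 6, −78 → 0 °C; 1 M HCl
Reagents that add atoms: none
Why: Acylation of the acetoacetate dianion at its terminal carbon by a Weinreb amide should give the 3,5-dioxo ester, the chelated tetrahedral adduct preventing over-addition and the excess dianion absorbing both the acidity of the product and any enolisation of the arylacetamide.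

Step 5
Reactants: 9 methyl 6-[2-(benzyloxy)-5-bromophenyl]-3,5-dioxohexanoate
Product: 11 2-[2-(benzyloxy)-5-bromophenyl]benzene-1,3,5-triol, via 2-[2-(benzyloxy)-5-bromophenyl]cyclohexane-1,3,5-trione 10 (not isolated)
Conditions: Mg(OMe)2 (4 equiv, commercial solution in MeOH), MeOH (0.02 M), reflux, Ar; then 1 M HCl, 0 °C
Reagents that add atoms: none
Why: Proposed new method: Mg(OMe)2 binds the C3/C5 diketone as its chelated enolate, which leaves the C1 ester un-enolised, and reversible deprotonation of the benzylic C6 (acidified by the C5 carbonyl and the aryl ring) gives a carbanion that adds to C1 and expels methoxide, so that the C6–C1 bond, the future C8–C7 bond of unit 2, forms in a Claisen condensation. The closest known reactions are the Mg(OMe)2-mediated Claisen cyclisation of 3,5,7-triketo esters to acylphloroglucinols, the Claisen ring closure of malonate- and acetonedicarboxylate-derived 3,5-dioxo esters to phloroglucinol carboxylates and the Dieckmann-type closure of 6-aryl-5-oxohexanoates to 2-arylcyclohexane-1,3-diones; new is a 3,5-dioxo ester whose C6 nucleophile is activated by one ketone and an aryl group only. Ring A of unit 2 closes in a 6-(enolendo)-exo-trig mode and trione 10 enolises at once to the phloroglucinolate, which makes the C-acylation irreversible. No stereocentre is created. The selectivity required is C-acylation by C6 over O-acylation by the C5 enol oxygen (4-hydroxy-2-pyrone); it rests on thermodynamic control, because methoxide reopens the pyrone to the diketo ester whereas the aromatic phloroglucinolate cannot revert, and high dilution under argon holds back intermolecular condensation and air oxidation.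

Step 6
Reactants: 11 2-[2-(benzyloxy)-5-bromophenyl]benzene-1,3,5-triol
Product: 13 1-{3-[2-(benzyloxy)-5-bromophenyl]-2,4,6-trihydroxyphenyl}ethanone, via ketiminium chloride 12 (not isolated)
Conditions: MeCN, ZnCl2, HCl (g), Et2O, 0 °C; then H2O, reflux
Reagents that add atoms: acetonitrile, CC#N; water, O
Why: Hoesch acylation, in which the nitrilium species attacks one of the two equivalent free positions of the phloroglucinol ring and the ketiminium salt is hydrolysed to the methyl ketone; one acyl group deactivates the ring against a second, and a benzyl ether lost here would be put back in step 7 with one more equivalent of BnBr.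

Step 7
Reactants: 13 1-{3-[2-(benzyloxy)-5-bromophenyl]-2,4,6-trihydroxyphenyl}ethanone
Product: 14 1-{4,6-bis(benzyloxy)-3-[2-(benzyloxy)-5-bromophenyl]-2-hydroxyphenyl}ethanone
Conditions: BnBr (2.1 equiv), K2CO3, DMF, rt
Reagents that add atoms: benzyl bromide, BrCc1ccccc1
Why: Williamson etherification under steric and hydrogen-bond control, in which the non-chelated 4-OH should react first and the 6-OH flanked by hydrogen second, while the 2-OH wedged between the acetyl group and the aryl ring stays chelated to the carbonyl and free, as in the dialkylation of 3-substituted phloroacetophenones.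

Step 8
Reactants: 14 1-{4,6-bis(benzyloxy)-3-[2-(benzyloxy)-5-bromophenyl]-2-hydroxyphenyl}ethanone; 15 4-(benzyloxy)benzaldehyde
Product: 16 (2E)-1-{4,6-bis(benzyloxy)-3-[2-(benzyloxy)-5-bromophenyl]-2-hydroxyphenyl}-3-[4-(benzyloxy)phenyl]prop-2-en-1-one
Conditions: KOH (50% aq), EtOH/THF, rt; then dilute HCl
Reagents that add atoms: none
Why: Claisen–Schmidt condensation with a non-enolisable aldehyde, in which dehydration of the aldol should give the conjugated enone in its thermodynamically preferred E geometry.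

Step 9
Reactants: 16 (2E)-1-{4,6-bis(benzyloxy)-3-[2-(benzyloxy)-5-bromophenyl]-2-hydroxyphenyl}-3-[4-(benzyloxy)phenyl]prop-2-en-1-one
Product: 17 5,7-bis(benzyloxy)-8-[2-(benzyloxy)-5-bromophenyl]-2-[4-(benzyloxy)phenyl]-4H-chromen-4-one
Conditions: I2 (10 mol%), DMSO, 130 °C
Reagents that add atoms: none
Why: Iodine-catalysed oxidative cyclisation of a 2'-hydroxychalcone (oxa-Michael closure, then dehydrogenation with DMSO as terminal oxidant), in which the only free phenol is the one beside the biaryl bond, so ring C of unit 2 should close to the 8-aryl flavone.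

Step 10
Reactants: 17 5,7-bis(benzyloxy)-8-[2-(benzyloxy)-5-bromophenyl]-2-[4-(benzyloxy)phenyl]-4H-chromen-4-one
Product: 18 4-(benzyloxy)-3-{5,7-bis(benzyloxy)-2-[4-(benzyloxy)phenyl]-4-oxo-4H-chromen-8-yl}benzaldehyde
Conditions: Pd(OAc)2 (1 mol%), di(1-adamantyl)-n-butylphosphine (3 mol%), TMEDA (1 equiv), CO/H2 (1:1, 5 bar), toluene, 100 °C
Reagents that add atoms: carbon monoxide, [C-]#[O+]
Why: Palladium-catalysed reductive carbonylation of an unhindered aryl bromide (oxidative addition to zerovalent palladium, CO insertion, hydrogenolysis of the acyl complex), a formylation under which the chromone and the benzyl ethers should be inert.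

Step 11
Reactants: 19 1-(2,6-dihydroxy-4-methoxyphenyl)ethanone
Product: 20 1-[2-(benzyloxy)-6-hydroxy-4-methoxyphenyl]ethanone
Conditions: BnBr (1.05 equiv), K2CO3, acetone, reflux
Reagents that add atoms: benzyl bromide, BrCc1ccccc1
Why: Williamson mono-benzylation, which should stop after one ether because the remaining hydroxyl is chelated to the acetyl carbonyl.

Step 12
Reactants: 18 4-(benzyloxy)-3-{5,7-bis(benzyloxy)-2-[4-(benzyloxy)phenyl]-4-oxo-4H-chromen-8-yl}benzaldehyde; 20 1-[2-(benzyloxy)-6-hydroxy-4-methoxyphenyl]ethanone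
Product: 21 (2E)-1-[2-(benzyloxy)-6-hydroxy-4-methoxyphenyl]-3-(4-(benzyloxy)-3-{5,7-bis(benzyloxy)-2-[4-(benzyloxy)phenyl]-4-oxo-4H-chromen-8-yl}phenyl)prop-2-en-1-one
Conditions: KOH (powdered, 5 equiv), EtOH/THF, rt; then dilute HCl
Reagents that add atoms: none
Why: Claisen–Schmidt condensation of the acetophenone enolate with the non-enolisable aryl aldehyde to the E-chalcone, the electron-rich 5,7-dialkoxychromone of unit 2 being expected to tolerate hydroxide at room temperature.

Step 13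
Reactants: 21 (2E)-1-[2-(benzyloxy)-6-hydroxy-4-methoxyphenyl]-3-(4-(benzyloxy)-3-{5,7-bis(benzyloxy)-2-[4-(benzyloxy)phenyl]-4-oxo-4H-chromen-8-yl}phenyl)prop-2-en-1-one
Product: 22 5-(benzyloxy)-2-(4-(benzyloxy)-3-{5,7-bis(benzyloxy)-2-[4-(benzyloxy)phenyl]-4-oxo-4H-chromen-8-yl}phenyl)-7-methoxy-4H-chromen-4-one
Conditions: I2 (10 mol%), DMSO, 130 °C
Reagents that add atoms: none
Why: The same iodine-catalysed oxidative cyclisation of a 2'-hydroxychalcone as in step 9 should close ring C of unit 1 onto its only free phenol.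

Step 14
Reactants: 22 5-(benzyloxy)-2-(4-(benzyloxy)-3-{5,7-bis(benzyloxy)-2-[4-(benzyloxy)phenyl]-4-oxo-4H-chromen-8-yl}phenyl)-7-methoxy-4H-chromen-4-one
Product: 23 sequoiaflavone
Conditions: H2 (1 atm), 10% Pd/C, THF/MeOH, rt
Reagents that add atoms: none
Why: Catalytic hydrogenolysis should cleave the five aryl benzyl ethers while the aryl methyl ether and the two chromone double bonds stay untouched at 1 atm and room temperature.

**Compound list**

1 | (2-hydroxyphenyl)acetic acid | OC(=O)Cc1ccccc1O | starting material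
2 | (5-bromo-2-hydroxyphenyl)acetic acid | OC(=O)Cc1cc(Br)ccc1O | intermediate
3 | benzyl [2-(benzyloxy)-5-bromophenyl]acetate | O=C(Cc1cc(Br)ccc1OCc1ccccc1)OCc1ccccc1 | intermediate
4 | [2-(benzyloxy)-5-bromophenyl]acetic acid | OC(=O)Cc1cc(Br)ccc1OCc1ccccc1 | intermediate
5 | 1-{[2-(benzyloxy)-5-bromophenyl]acetyl}-1H-imidazole | O=C(Cc1cc(Br)ccc1OCc1ccccc1)n1ccnc1 | intermediate
6 | 2-[2-(benzyloxy)-5-bromophenyl]-N-methoxy-N-methylacetamide | CON(C)C(=O)Cc1cc(Br)ccc1OCc1ccccc1 | intermediate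
7 | methyl acetoacetate | COC(=O)CC(C)=O | starting material
8 | methyl acetoacetate dianion (sodium lithium salt) | [Na+].[Li+].COC(=O)[CH-]C(=O)[CH2-] | intermediate
9 | methyl 6-[2-(benzyloxy)-5-bromophenyl]-3,5-dioxohexanoate | COC(=O)CC(=O)CC(=O)Cc1cc(Br)ccc1OCc1ccccc1 | intermediate
10 | 2-[2-(benzyloxy)-5-bromophenyl]cyclohexane-1,3,5-trione | O=C1CC(=O)C(c2cc(Br)ccc2OCc2ccccc2)C(=O)C1 | intermediate
11 | 2-[2-(benzyloxy)-5-bromophenyl]benzene-1,3,5-triol | Oc1cc(O)c(c(O)c1)-c1cc(Br)ccc1OCc1ccccc1 | intermediate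
12 | 1-{3-[2-(benzyloxy)-5-bromophenyl]-2,4,6-trihydroxyphenyl}ethan-1-iminium chloride | CC(=N)c1c(O)cc(O)c(-c2cc(Br)ccc2OCc2ccccc2)c1O.Cl | intermediate
13 | 1-{3-[2-(benzyloxy)-5-bromophenyl]-2,4,6-trihydroxyphenyl}ethanone | CC(=O)c1c(O)cc(O)c(-c2cc(Br)ccc2OCc2ccccc2)c1O | intermediate
14 | 1-{4,6-bis(benzyloxy)-3-[2-(benzyloxy)-5-bromophenyl]-2-hydroxyphenyl}ethanone | CC(=O)c1c(OCc2ccccc2)cc(OCc2ccccc2)c(-c2cc(Br)ccc2OCc2ccccc2)c1O | intermediate
15 | 4-(benzyloxy)benzaldehyde | O=Cc1ccc(OCc2ccccc2)cc1 | starting material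
16 | (2E)-1-{4,6-bis(benzyloxy)-3-[2-(benzyloxy)-5-bromophenyl]-2-hydroxyphenyl}-3-[4-(benzyloxy)phenyl]prop-2-en-1-one | O=C(/C=C/c1ccc(OCc2ccccc2)cc1)c1c(OCc2ccccc2)cc(OCc2ccccc2)c(-c2cc(Br)ccc2OCc2ccccc2)c1O | intermediate
17 | 5,7-bis(benzyloxy)-8-[2-(benzyloxy)-5-bromophenyl]-2-[4-(benzyloxy)phenyl]-4H-chromen-4-one | O=c1cc(-c2ccc(OCc3ccccc3)cc2)oc2c(-c3cc(Br)ccc3OCc3ccccc3)c(OCc3ccccc3)cc(OCc3ccccc3)c12 | intermediate
18 | 4-(benzyloxy)-3-{5,7-bis(benzyloxy)-2-[4-(benzyloxy)phenyl]-4-oxo-4H-chromen-8-yl}benzaldehyde | O=Cc1ccc(OCc2ccccc2)c(c1)-c1c(OCc2ccccc2)cc(OCc2ccccc2)c2c(=O)cc(-c3ccc(OCc4ccccc4)cc3)oc12 | intermediate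
19 | 1-(2,6-dihydroxy-4-methoxyphenyl)ethanone | CC(=O)c1c(O)cc(OC)cc1O | starting material
20 | 1-[2-(benzyloxy)-6-hydroxy-4-methoxyphenyl]ethanone | CC(=O)c1c(O)cc(OC)cc1OCc1ccccc1 | intermediate
21 | (2E)-1-[2-(benzyloxy)-6-hydroxy-4-methoxyphenyl]-3-(4-(benzyloxy)-3-{5,7-bis(benzyloxy)-2-[4-(benzyloxy)phenyl]-4-oxo-4H-chromen-8-yl}phenyl)prop-2-en-1-one | COc1cc(O)c(C(=O)/C=C/c2ccc(OCc3ccccc3)c(c2)-c2c(OCc3ccccc3)cc(OCc3ccccc3)c3c(=O)cc(-c4ccc(OCc5ccccc5)cc4)oc23)c(OCc2ccccc2)c1 | intermediate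
22 | 5-(benzyloxy)-2-(4-(benzyloxy)-3-{5,7-bis(benzyloxy)-2-[4-(benzyloxy)phenyl]-4-oxo-4H-chromen-8-yl}phenyl)-7-methoxy-4H-chromen-4-one | COc1cc(OCc2ccccc2)c2c(=O)cc(-c3ccc(OCc4ccccc4)c(c3)-c3c(OCc4ccccc4)cc(OCc4ccccc4)c4c(=O)cc(-c5ccc(OCc6ccccc6)cc5)oc34)oc2c1 | intermediate
23 | sequoiaflavone | COc1cc(O)c2c(=O)cc(-c3ccc(O)c(-c4c(O)cc(O)c5c(=O)cc(-c6ccc(O)cc6)oc45)c3)oc2c1 | target

**Step count**

Total steps: 14. Longest linear sequence: 13 steps (steps 1–10 and 12–14, from 1).

**Steps most likely to fail**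

Step 5 (the step proposed as new chemistry).
- What may go wrong: O-acylation to the 4-hydroxy-2-pyrone, retro-Claisen methanolysis of the diketone or intermolecular condensation may outrun the C6-to-C1 ring closure.
- Fallback: the C8–C3' bond would then be made by a Suzuki–Miyaura coupling. The fallback sets out from 4-(benzyloxy)benzaldehyde 15 and comes back to the route at aldehyde 18.
- Commercial 1-[2,4-bis(benzyloxy)-6-hydroxyphenyl]ethanone would be iodinated ortho to its free hydroxyl with benzyltrimethylammonium dichloroiodate and CaCO3 in CH2Cl2/MeOH to give 1-[4,6-bis(benzyloxy)-2-hydroxy-3-iodophenyl]ethanone F1.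
- Claisen–Schmidt condensation of F1 with 15 (KOH, EtOH/THF, rt) would give (2E)-1-[4,6-bis(benzyloxy)-2-hydroxy-3-iodophenyl]-3-[4-(benzyloxy)phenyl]prop-2-en-1-one F2, and I2/DMSO cyclisation would give 5,7-bis(benzyloxy)-2-[4-(benzyloxy)phenyl]-8-iodo-4H-chromen-4-one F3.
- Miyaura borylation of commercial 4-(benzyloxy)-3-bromobenzaldehyde (B2pin2, PdCl2(dppf), KOAc, dioxane, 80 °C) would give 4-(benzyloxy)-3-(4,4,5,5-tetramethyl-1,3,2-dioxaborolan-2-yl)benzaldehyde F4.
- Coupling of F3 with F4 (Pd(PPh3)4, K2CO3, DMF/H2O, 90 °C) would deliver 18, which enters step 12.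

Step 7.
- What may go wrong: benzylation may fall on the hydroxyl beside the biaryl bond instead of the 6-OH, or run on to over-alkylation or C-benzylation, so that the later ring closure is misdirected toward the 6-aryl flavone.
- Fallback: the hydroxyls would be differentiated before the acetyl group is introduced. The fallback sets out from triol 11 and comes back at 14.
- Mitsunobu etherification of 11 with benzyl alcohol (1 equiv, PPh3, DIAD, THF, 0 °C) should select the unhindered hydroxyl para to the aryl group and give 5-(benzyloxy)-2-[2-(benzyloxy)-5-bromophenyl]benzene-1,3-diol F5.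
- Hoesch acylation (MeCN, ZnCl2, HCl, Et2O, 0 °C; then H2O, heat) at one of the two equivalent free positions would pass through 1-{6-(benzyloxy)-3-[2-(benzyloxy)-5-bromophenyl]-2,4-dihydroxyphenyl}ethan-1-iminium chloride F6 to 1-{6-(benzyloxy)-3-[2-(benzyloxy)-5-bromophenyl]-2,4-dihydroxyphenyl}ethanone F7.
- In F7 only the 4-OH is not chelated, so BnBr (1 equiv), K2CO3, acetone would give 14.

Step 12.
- What may go wrong: hydroxide may open the pyranone ring of unit 2 (retro-Claisen degradation) while the aldol condensation of the hindered partners is slow.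
- Fallback: ring C of unit 1 would be built by a Baker–Venkataraman sequence without hydroxide. The fallback sets out from aldehyde 18 (with 20) and comes back at 22.
- Pinnick oxidation of 18 (NaClO2, NaH2PO4, 2-methylbut-2-ene, t-BuOH/THF/H2O) would give 4-(benzyloxy)-3-{5,7-bis(benzyloxy)-2-[4-(benzyloxy)phenyl]-4-oxo-4H-chromen-8-yl}benzoic acid F8.
- Esterification with the phenol of 20 (EDC·HCl, DMAP, CH2Cl2) would give 2-acetyl-3-(benzyloxy)-5-methoxyphenyl 4-(benzyloxy)-3-{5,7-bis(benzyloxy)-2-[4-(benzyloxy)phenyl]-4-oxo-4H-chromen-8-yl}benzoate F9.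
- Acyl transfer with LiN(SiMe3)2 (THF, −78 → 0 °C) would give 1-[2-(benzyloxy)-6-hydroxy-4-methoxyphenyl]-3-(4-(benzyloxy)-3-{5,7-bis(benzyloxy)-2-[4-(benzyloxy)phenyl]-4-oxo-4H-chromen-8-yl}phenyl)propane-1,3-dione F10.
- Cyclodehydration (p-TsOH, toluene, 90 °C) would give 22.

**Further compounds**

F1 | step 5 | 1-[4,6-bis(benzyloxy)-2-hydroxy-3-iodophenyl]ethanone | CC(=O)c1c(OCc2ccccc2)cc(OCc2ccccc2)c(I)c1O
F2 | step 5 | (2E)-1-[4,6-bis(benzyloxy)-2-hydroxy-3-iodophenyl]-3-[4-(benzyloxy)phenyl]prop-2-en-1-one | O=C(/C=C/c1ccc(OCc2ccccc2)cc1)c1c(OCc2ccccc2)cc(OCc2ccccc2)c(I)c1O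
F3 | step 5 | 5,7-bis(benzyloxy)-2-[4-(benzyloxy)phenyl]-8-iodo-4H-chromen-4-one | O=c1cc(-c2ccc(OCc3ccccc3)cc2)oc2c(I)c(OCc3ccccc3)cc(OCc3ccccc3)c12
F4 | step 5 | 4-(benzyloxy)-3-(4,4,5,5-tetramethyl-1,3,2-dioxaborolan-2-yl)benzaldehyde | O=Cc1ccc(OCc2ccccc2)c(c1)B1OC(C)(C)C(C)(C)O1
F5 | step 7 | 5-(benzyloxy)-2-[2-(benzyloxy)-5-bromophenyl]benzene-1,3-diol | Oc1cc(OCc2ccccc2)cc(O)c1-c1cc(Br)ccc1OCc1ccccc1
F6 | step 7 | 1-{6-(benzyloxy)-3-[2-(benzyloxy)-5-bromophenyl]-2,4-dihydroxyphenyl}ethan-1-iminium chloride | CC(=N)c1c(OCc2ccccc2)cc(O)c(-c2cc(Br)ccc2OCc2ccccc2)c1O.Cl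
F7 | step 7 | 1-{6-(benzyloxy)-3-[2-(benzyloxy)-5-bromophenyl]-2,4-dihydroxyphenyl}ethanone | CC(=O)c1c(OCc2ccccc2)cc(O)c(-c2cc(Br)ccc2OCc2ccccc2)c1O
F8 | step 12 | 4-(benzyloxy)-3-{5,7-bis(benzyloxy)-2-[4-(benzyloxy)phenyl]-4-oxo-4H-chromen-8-yl}benzoic acid | OC(=O)c1ccc(OCc2ccccc2)c(c1)-c1c(OCc2ccccc2)cc(OCc2ccccc2)c2c(=O)cc(-c3ccc(OCc4ccccc4)cc3)oc12
F9 | step 12 | 2-acetyl-3-(benzyloxy)-5-methoxyphenyl 4-(benzyloxy)-3-{5,7-bis(benzyloxy)-2-[4-(benzyloxy)phenyl]-4-oxo-4H-chromen-8-yl}benzoate | CC(=O)c1c(OCc2ccccc2)cc(OC)cc1OC(=O)c1ccc(OCc2ccccc2)c(c1)-c1c(OCc2ccccc2)cc(OCc2ccccc2)c2c(=O)cc(-c3ccc(OCc4ccccc4)cc3)oc12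
F10 | step 12 | 1-[2-(benzyloxy)-6-hydroxy-4-methoxyphenyl]-3-(4-(benzyloxy)-3-{5,7-bis(benzyloxy)-2-[4-(benzyloxy)phenyl]-4-oxo-4H-chromen-8-yl}phenyl)propane-1,3-dione | COc1cc(O)c(C(=O)CC(=O)c2ccc(OCc3ccccc3)c(c2)-c2c(OCc3ccccc3)cc(OCc3ccccc3)c3c(=O)cc(-c4ccc(OCc5ccccc5)cc4)oc23)c(OCc2ccccc2)c1
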